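Product climbs more slowly in the red run, which carries more protic impurity, than in the green run: 54.1 % against 59.7 % at 10 h.

all flasks: starting material 0.097 M
- green: reagent 0.097 M; protic impurity 2.4 mM; run made earlier
- red: reagent 0.097 M; protic impurity 9.7 mM; run made earlier
- flask: reagent 0.0970 M; protic impurity 4.85 mM; time 10 h

- green (time / h: product / %): 1.33: 21.7; 3.00: 36.8; 4.00: 41.8; 6.00: 50.9; 8.00: 55.5; 10.0: 59.7
- red (time / h: product / %): 0.833: 14.4; 1.33: 20.2; 2.00: 26.3; 3.00: 32.9; 4.00: 39.0; 6.00: 44.7; 10.0: 54.1

(scatter of a reading: 0.5 percentage points)

- amount of product in percent of the starting material charged, at 30 min, 2.5 h and 10 h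



The first way to the flask at 10 h uses the readings directly. The flask's protic impurity lies between green and red at a weight of 0.336, and straight interpolation gives 57.8 %.

The second way supposes that each protic impurity quickly takes one starting material, as limiting reagent of that side reaction, its charge being less than that of starting material. The free charge, the share of starting material left to make product after that loss, is then 95.0 % in the flask, 97.5 % in green and 90.0 % in red. Free charge minus product is the starting material still present, and a third-order law makes its inverse square rise linearly with time. At 10 h, the slope without the subtraction is 0.516 h⁻¹ in green and 0.375 h⁻¹ in red. With it, the slopes are 0.594 h⁻¹ and 0.652 h⁻¹, closer to each other than without it. Red already reads 0.618 h⁻¹ at 0.833 h.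

Their mean, 0.623 h⁻¹, gives the flask 58.1 %. The two ways differ by 0.30 percentage points, but both rest on the same two readings at 10 h, each with a scatter of 0.5 points, so this gap does not test those readings, and 58.1 % remains an estimate that carries their scatter. The mean slope at 3.00 h, 0.582 h⁻¹, gives 10.5 % at 30 min and 32.5 % at 2.5 h, supposing the side reaction is over by 30 min.

The forecast, reading the behaviour as “effectively third order”, gives 10 %, 32 % and 57.9 %, each less than one percentage point from this reckoning.

The flask gives 10.5 %, 32.5 % and 57.3 %. Its quenched substrate stands at 5.00 % at 1.00 h and at 5.00 % at 10.0 h, matching the charge minus the free charge, 5.00 %.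

    starting material + protic impurity → quenched substrate (k = 2.10 M⁻¹ min⁻¹)
    starting material + reagent → product, rate k2*[starting material]^2*[reagent] (k = 0.479 M⁻² min⁻¹)

Free charge minus product leaves 37.7 % for the flask at 10 h, where it holds 37.7 % starting material. The same subtraction on the red run's reading leaves 35.9 % starting material at 10.0 h.

The runs are calculated for an exercise; noise was put on by code.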